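**Strategy.** The target is cut at the C4–O–C4 ether into two 7,8,4'-trioxygenated flavan-3,4-diol units that differ only at C2. Everything rests on closing ring C of each unit between C3 and C4 by a samarium diiodide pinacol cyclisation of an aryloxy dialdehyde, which exploits the vicinal cis oxygens on C3 and C4 of ring C. In the (2S) unit this one operation forms the C3–C4 bond and sets C3 and C4 by relay from C2, the only stereocenter made by catalysis (iridium allylic etherification). Its precursor is an open-chain 2-(1-aryl-2-oxoethoxy)benzaldehyde. The (2S) diol then serves as C4 electrophile and the all-cis (2R) unit as the alcohol.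

Key step: step 8

Remark on the chemistry: the (Ra,Rc,Rc) phosphoramidite is assumed to give the (R)-ether 8 from carbonate 6 and aryloxide 7, by analogy with simple cinnamyl carbonates. If the sense of induction is the opposite, the two ligand enantiomers are exchanged between steps 6 and 10 and nothing else changes.

**Step 1**
Reactants: 1 2,3,4-trihydroxybenzaldehyde
Product: 2 3,4-bis(benzyloxy)-2-hydroxybenzaldehyde
Conditions: BnBr (2.05 equiv), K2CO3 (2.1 equiv), DMF, rt
Reagents that add atoms: benzyl bromide BrCc1ccccc1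
Why: Williamson etherification, in which the 2-OH is held in a hydrogen bond to the formyl group and is the least nucleophilic, so the 4- and 3-oxygens should be benzylated first.

**Step 2**
Reactants: 3 4-(benzyloxy)benzaldehyde
Product: 4 ethyl (2E)-3-[4-(benzyloxy)phenyl]prop-2-enoate
Conditions: (EtO)2P(O)CH2CO2Et, NaH, THF, 0 °C to rt
Reagents that add atoms: triethyl phosphonoacetate CCOC(=O)CP(=O)(OCC)OCC
Why: Horner–Wadsworth–Emmons olefination with a stabilised phosphonate should give the (E)-cinnamate.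

**Step 3**
Reactants: 4 ethyl (2E)-3-[4-(benzyloxy)phenyl]prop-2-enoate
Product: 5 (2E)-3-[4-(benzyloxy)phenyl]prop-2-en-1-ol
Conditions: i-Bu2AlH (2.2 equiv), CH2Cl2, −78 °C; aq. potassium sodium tartrate
Reagents that add atoms: none
Why: 1,2-reduction of the unsaturated ester by i-Bu2AlH should give the allylic alcohol without touching the alkene.

**Step 4**
Reactants: 5 (2E)-3-[4-(benzyloxy)phenyl]prop-2-en-1-ol
Product: 6 (2E)-3-[4-(benzyloxy)phenyl]prop-2-en-1-yl methyl carbonate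
Conditions: ClCO2Me, pyridine, CH2Cl2, 0 °C
Reagents that add atoms: methyl chloroformate COC(=O)Cl
Why: O-acylation of the primary allylic alcohol installs the carbonate leaving group needed for allylic substitution.

**Step 5**
Reactants: 2 3,4-bis(benzyloxy)-2-hydroxybenzaldehyde
Product: 7 sodium 2,3-bis(benzyloxy)-6-formylphenolate
Conditions: NaH (1.0 equiv), THF, 0 °C to rt; evaporated, solid washed with pentane, dried in vacuo, stored under Ar
Reagents that add atoms: sodium hydride [Na+].[H-]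
Why: Irreversible acid–base reaction of the phenol with NaH gives the aryloxide, a salicylaldehyde-type sodium salt that can be isolated as a solid, so that one batch serves as the preformed nucleophile of both enantiomeric allylic etherifications.

**Step 6**
Reactants: 7 sodium 2,3-bis(benzyloxy)-6-formylphenolate; 6 (2E)-3-[4-(benzyloxy)phenyl]prop-2-en-1-yl methyl carbonate
Product: 8 3,4-bis(benzyloxy)-2-{[(1R)-1-[4-(benzyloxy)phenyl]prop-2-en-1-yl]oxy}benzaldehyde
Conditions: 7 (1.2 equiv), [Ir(cod)Cl]2 (2 mol %), (Ra,Rc,Rc)-binaphthyl N,N-bis(1-phenylethyl)phosphoramidite (4 mol %, pre-activated with n-PrNH2), THF, rt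
Reagents that add atoms: none
Why: Iridium-catalysed asymmetric allylic etherification, in which the cyclometalated complex formed from [Ir(cod)Cl]2 and the phosphoramidite ionises the linear carbonate and the aryloxide attacks the aryl-bearing allyl terminus, so the ligand sets the C–O stereocenter (the later C2) and both blocked ortho positions exclude a Claisen rearrangement.

**Step 7**
Reactants: 8 3,4-bis(benzyloxy)-2-{[(1R)-1-[4-(benzyloxy)phenyl]prop-2-en-1-yl]oxy}benzaldehyde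
Product: 10 3,4-bis(benzyloxy)-2-{[(1S)-1-[4-(benzyloxy)phenyl]-2-oxoethyl]oxy}benzaldehyde, via secondary ozonide 9 (not isolated)
Conditions: O3, CH2Cl2, −78 °C; then PPh3, −78 to 0 °C; crude used at once
Reagents that add atoms: ozone [O-][O+]=O
Why: Ozonolysis with reductive work-up cleaves the monosubstituted alkene faster than the arenes, and the neutral cold conditions should leave the epimerisable C–H next to the new aldehyde untouched (the descriptor changes from R to S only through the priority rules).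

**Step 8**
Reactants: 10 3,4-bis(benzyloxy)-2-{[(1S)-1-[4-(benzyloxy)phenyl]-2-oxoethyl]oxy}benzaldehyde
Product: 11 (2S,3R,4R)-7,8-bis(benzyloxy)-2-[4-(benzyloxy)phenyl]-3,4-dihydro-2H-chromene-3,4-diol
Conditions: SmI2 (2.5 equiv), t-BuOH (2.2 equiv), THF (0.01 M), −78 to −20 °C
Reagents that add atoms: none
Why: Single-electron transfer from SmI2 to the more easily reduced aryl aldehyde gives a samarium ketyl at the future C4, which adds to the samarium-bound aliphatic aldehyde carbon (future C3), and a second electron then gives the diolate of trivalent samarium, protonated by t-BuOH. The closest known reaction type is the SmI2 pinacol cyclisation of 1,6-dialdehydes to cis-cyclohexane-1,2-diols. Ring C closes by 6-exo-trig attack of the C4 ketyl on the C3 carbonyl carbon. C3 is controlled by the C2 stereocenter, because in the chair-like transition state the 2-aryl group is equatorial and the C3–O bond is equatorial and anti to the ring C2–O1 bond, which places 3-O trans to the aryl group; C4 is controlled by the samarium centre that bridges both oxygens and enforces the 3,4-cis diol. The step needs ring closure to outrun intermolecular coupling, loss of aryloxide from the α-aryloxy aldehyde and enolisation at C2, and this should be secured by high dilution, the six-membered array of the two carbonyls and the neutral cold medium.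

**Step 9**
Reactants: 11 (2S,3R,4R)-7,8-bis(benzyloxy)-2-[4-(benzyloxy)phenyl]-3,4-dihydro-2H-chromene-3,4-diol
Product: 12 (2S,3S)-4-(benzylsulfanyl)-7,8-bis(benzyloxy)-2-[4-(benzyloxy)phenyl]-3,4-dihydro-2H-chromen-3-ol (both C4 epimers, used as the mixture)
Conditions: BnSH (3 equiv), BF3·OEt2 (0.2 equiv), CH2Cl2, −40 °C
Reagents that add atoms: phenylmethanethiol SCc1ccccc1
Why: Acid-catalysed thiolysis (SN1) of the benzylic 4-OH through the cation stabilised by the para 7-benzyloxy group gives a donor that AgBF4 can activate later without acid, and its C4 configuration is immaterial.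

**Step 10**
Reactants: 7 sodium 2,3-bis(benzyloxy)-6-formylphenolate; 6 (2E)-3-[4-(benzyloxy)phenyl]prop-2-en-1-yl methyl carbonate
Product: 13 3,4-bis(benzyloxy)-2-{[(1S)-1-[4-(benzyloxy)phenyl]prop-2-en-1-yl]oxy}benzaldehyde
Conditions: 7 (1.2 equiv), [Ir(cod)Cl]2 (2 mol %), (Sa,Sc,Sc)-binaphthyl N,N-bis(1-phenylethyl)phosphoramidite (4 mol %, pre-activated with n-PrNH2), THF, rt
Reagents that add atoms: none
Why: The same iridium-catalysed asymmetric allylic etherification with the enantiomeric ligand should give the mirror-image ether, which sets C2 of the (2R) unit.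

**Step 11**
Reactants: 13 3,4-bis(benzyloxy)-2-{[(1S)-1-[4-(benzyloxy)phenyl]prop-2-en-1-yl]oxy}benzaldehyde
Product: 15 3,4-bis(benzyloxy)-2-{[(1R)-1-[4-(benzyloxy)phenyl]-2-oxoethyl]oxy}benzaldehyde, via secondary ozonide 14 (not isolated)
Conditions: O3, CH2Cl2, −78 °C; then PPh3, −78 to 0 °C; crude used at once
Reagents that add atoms: ozone [O-][O+]=O
Why: Ozonolysis with reductive work-up, as in step 7.

**Step 12**
Reactants: 15 3,4-bis(benzyloxy)-2-{[(1R)-1-[4-(benzyloxy)phenyl]-2-oxoethyl]oxy}benzaldehyde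
Product: 16 (2R,3S,4S)-7,8-bis(benzyloxy)-2-[4-(benzyloxy)phenyl]-3,4-dihydro-2H-chromene-3,4-diol
Conditions: SmI2 (2.5 equiv), t-BuOH (2.2 equiv), THF (0.01 M), −78 to −20 °C
Reagents that add atoms: none
Why: The SmI2 pinacol cyclisation of step 8 in the mirror-image series should close ring C of the second unit with the same 2,3-trans-3,4-cis relay from C2.

**Step 13**
Reactants: 16 (2R,3S,4S)-7,8-bis(benzyloxy)-2-[4-(benzyloxy)phenyl]-3,4-dihydro-2H-chromene-3,4-diol
Product: 17 (2R,3R)-7,8-bis(benzyloxy)-2-[4-(benzyloxy)phenyl]-3-hydroxy-2,3-dihydro-4H-chromen-4-one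
Conditions: DDQ (1.2 equiv), 1,4-dioxane, rt
Reagents that add atoms: none
Why: DDQ oxidation of a benzylic alcohol by hydride abstraction from the electron-rich C4–H (para to the 7-benzyloxy group) should give the 4-ketone and leave the non-benzylic 3-OH alone.

**Step 14**
Reactants: 17 (2R,3R)-7,8-bis(benzyloxy)-2-[4-(benzyloxy)phenyl]-3-hydroxy-2,3-dihydro-4H-chromen-4-one
Product: 18 (2R,3S)-7,8-bis(benzyloxy)-2-[4-(benzyloxy)phenyl]-4-oxo-3,4-dihydro-2H-chromen-3-yl benzoate
Conditions: PhCO2H, PPh3, DIAD, THF, 0 °C to rt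
Reagents that add atoms: benzoic acid O=C(O)c1ccccc1
Why: Mitsunobu reaction, in which benzoate displaces the equatorial oxyphosphonium group by SN2 at the carbon next to the ketone, so C3 is inverted to the 2,3-cis (axial) benzoate.

**Step 15**
Reactants: 18 (2R,3S)-7,8-bis(benzyloxy)-2-[4-(benzyloxy)phenyl]-4-oxo-3,4-dihydro-2H-chromen-3-yl benzoate
Product: 19 (2R,3R,4R)-7,8-bis(benzyloxy)-2-[4-(benzyloxy)phenyl]-4-hydroxy-3,4-dihydro-2H-chromen-3-yl benzoate
Conditions: NaBH4, CeCl3·7H2O, MeOH/THF, −78 °C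
Reagents that add atoms: none
Why: Luche reduction, in which hydride attacks C4 from the face opposite the axial 3-benzoyloxy group and gives the 4-OH cis to both neighbours, while the near-neutral cold medium should suppress benzoyl migration.

**Step 16**
Reactants: 12 (2S,3S)-4-(benzylsulfanyl)-7,8-bis(benzyloxy)-2-[4-(benzyloxy)phenyl]-3,4-dihydro-2H-chromen-3-ol; 19 (2R,3R,4R)-7,8-bis(benzyloxy)-2-[4-(benzyloxy)phenyl]-4-hydroxy-3,4-dihydro-2H-chromen-3-yl benzoate
Product: 20 (2R,3R,4R)-7,8-bis(benzyloxy)-2-[4-(benzyloxy)phenyl]-4-{[(2S,3R,4R)-7,8-bis(benzyloxy)-2-[4-(benzyloxy)phenyl]-3-hydroxy-3,4-dihydro-2H-chromen-4-yl]oxy}-3,4-dihydro-2H-chromen-3-yl benzoate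
Conditions: 19 (1.3 equiv), AgBF4 (1.5 equiv), 2,6-di-tert-butyl-4-methylpyridine, 4 Å MS, CH2Cl2, −78 to −30 °C, slow addition of 12
Reagents that add atoms: none
Why: AgBF4-promoted SN1 etherification of a 4-sulfanylflavan, in which the C4 cation of the 2,3-trans unit (2-aryl and 3-OH equatorial in the half-chair) should be trapped by the 4-OH of 19 pseudo-axially through a chair-like transition state, on the face trans to the 2-aryl group, to give the 3,4-cis ether, while C4 of 19 keeps its configuration because only its O–H bond reacts and the buffered medium does not ionise it.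

**Step 17**
Reactants: 20 the benzoate of step 16
Product: 21 (2R,3R,4R)-7,8-bis(benzyloxy)-2-[4-(benzyloxy)phenyl]-4-{[(2S,3R,4R)-7,8-bis(benzyloxy)-2-[4-(benzyloxy)phenyl]-3-hydroxy-3,4-dihydro-2H-chromen-4-yl]oxy}-3,4-dihydro-2H-chromen-3-ol
Conditions: K2CO3 (0.3 equiv), MeOH/THF, rt
Reagents that add atoms: none
Why: Base-catalysed transesterification removes the benzoate as methyl benzoate while no phenol is yet free.

**Step 18**
Reactants: 21 the hexabenzyl ether of step 17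
Product: 22 (2R,3R,4R)-2-(4-hydroxyphenyl)-4-{[(2S,3R,4R)-3,7,8-trihydroxy-2-(4-hydroxyphenyl)-3,4-dihydro-2H-chromen-4-yl]oxy}-3,4-dihydro-2H-chromene-3,7,8-triol (CNP0241481.1)
Conditions: H2 (1 atm), 10% Pd/C, EtOAc/MeOH, rt, stopped at full debenzylation
Reagents that add atoms: none
Why: Catalytic hydrogenolysis should cleave the six aryl benzyl ethers much faster than the hindered secondary dibenzylic ether in the absence of acid, and no stereocenter is touched.

**Compound list**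

1 | 2,3,4-trihydroxybenzaldehyde | O=Cc1ccc(O)c(O)c1O | starting material
2 | 3,4-bis(benzyloxy)-2-hydroxybenzaldehyde | O=Cc1ccc(OCc2ccccc2)c(OCc2ccccc2)c1O | intermediate
3 | 4-(benzyloxy)benzaldehyde | O=Cc1ccc(OCc2ccccc2)cc1 | starting material
4 | ethyl (2E)-3-[4-(benzyloxy)phenyl]prop-2-enoate | CCOC(=O)/C=C/c1ccc(OCc2ccccc2)cc1 | intermediate
5 | (2E)-3-[4-(benzyloxy)phenyl]prop-2-en-1-ol | OC/C=C/c1ccc(OCc2ccccc2)cc1 | intermediate
6 | (2E)-3-[4-(benzyloxy)phenyl]prop-2-en-1-yl methyl carbonate | COC(=O)OC/C=C/c1ccc(OCc2ccccc2)cc1 | intermediate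
7 | sodium 2,3-bis(benzyloxy)-6-formylphenolate | [Na+].[O-]c1c(C=O)ccc(OCc2ccccc2)c1OCc1ccccc1 | intermediate
8 | 3,4-bis(benzyloxy)-2-{[(1R)-1-[4-(benzyloxy)phenyl]prop-2-en-1-yl]oxy}benzaldehyde | C=C[C@@H](Oc1c(C=O)ccc(OCc2ccccc2)c1OCc1ccccc1)c1ccc(OCc2ccccc2)cc1 | intermediate
9 | 3,4-bis(benzyloxy)-2-{(S)-[4-(benzyloxy)phenyl](1,2,4-trioxolan-3-yl)methoxy}benzaldehyde (mixture at the trioxolane carbon) | O=Cc1ccc(OCc2ccccc2)c(OCc2ccccc2)c1O[C@H](C1OCOO1)c1ccc(OCc2ccccc2)cc1 | intermediate (not isolated)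
10 | 3,4-bis(benzyloxy)-2-{[(1S)-1-[4-(benzyloxy)phenyl]-2-oxoethyl]oxy}benzaldehyde | O=C[C@@H](Oc1c(C=O)ccc(OCc2ccccc2)c1OCc1ccccc1)c1ccc(OCc2ccccc2)cc1 | intermediate
11 | (2S,3R,4R)-7,8-bis(benzyloxy)-2-[4-(benzyloxy)phenyl]-3,4-dihydro-2H-chromene-3,4-diol | O[C@@H]1c2ccc(OCc3ccccc3)c(OCc3ccccc3)c2O[C@@H](c2ccc(OCc3ccccc3)cc2)[C@@H]1O | intermediate
12 | (2S,3S)-4-(benzylsulfanyl)-7,8-bis(benzyloxy)-2-[4-(benzyloxy)phenyl]-3,4-dihydro-2H-chromen-3-ol (C4 epimers) | S(Cc1ccccc1)C1c2ccc(OCc3ccccc3)c(OCc3ccccc3)c2O[C@@H](c2ccc(OCc3ccccc3)cc2)[C@@H]1O | intermediate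
13 | 3,4-bis(benzyloxy)-2-{[(1S)-1-[4-(benzyloxy)phenyl]prop-2-en-1-yl]oxy}benzaldehyde | C=C[C@H](Oc1c(C=O)ccc(OCc2ccccc2)c1OCc1ccccc1)c1ccc(OCc2ccccc2)cc1 | intermediate
14 | 3,4-bis(benzyloxy)-2-{(R)-[4-(benzyloxy)phenyl](1,2,4-trioxolan-3-yl)methoxy}benzaldehyde (mixture at the trioxolane carbon) | O=Cc1ccc(OCc2ccccc2)c(OCc2ccccc2)c1O[C@@H](C1OCOO1)c1ccc(OCc2ccccc2)cc1 | intermediate (not isolated)
15 | 3,4-bis(benzyloxy)-2-{[(1R)-1-[4-(benzyloxy)phenyl]-2-oxoethyl]oxy}benzaldehyde | O=C[C@H](Oc1c(C=O)ccc(OCc2ccccc2)c1OCc1ccccc1)c1ccc(OCc2ccccc2)cc1 | intermediate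
16 | (2R,3S,4S)-7,8-bis(benzyloxy)-2-[4-(benzyloxy)phenyl]-3,4-dihydro-2H-chromene-3,4-diol | O[C@H]1c2ccc(OCc3ccccc3)c(OCc3ccccc3)c2O[C@H](c2ccc(OCc3ccccc3)cc2)[C@H]1O | intermediate
17 | (2R,3R)-7,8-bis(benzyloxy)-2-[4-(benzyloxy)phenyl]-3-hydroxy-2,3-dihydro-4H-chromen-4-one | O=C1c2ccc(OCc3ccccc3)c(OCc3ccccc3)c2O[C@H](c2ccc(OCc3ccccc3)cc2)[C@H]1O | intermediate
18 | (2R,3S)-7,8-bis(benzyloxy)-2-[4-(benzyloxy)phenyl]-4-oxo-3,4-dihydro-2H-chromen-3-yl benzoate | O=C1c2ccc(OCc3ccccc3)c(OCc3ccccc3)c2O[C@H](c2ccc(OCc3ccccc3)cc2)[C@@H]1OC(=O)c1ccccc1 | intermediate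
19 | (2R,3R,4R)-7,8-bis(benzyloxy)-2-[4-(benzyloxy)phenyl]-4-hydroxy-3,4-dihydro-2H-chromen-3-yl benzoate | O[C@@H]1c2ccc(OCc3ccccc3)c(OCc3ccccc3)c2O[C@H](c2ccc(OCc3ccccc3)cc2)[C@@H]1OC(=O)c1ccccc1 | intermediate
20 | (2R,3R,4R)-7,8-bis(benzyloxy)-2-[4-(benzyloxy)phenyl]-4-{[(2S,3R,4R)-7,8-bis(benzyloxy)-2-[4-(benzyloxy)phenyl]-3-hydroxy-3,4-dihydro-2H-chromen-4-yl]oxy}-3,4-dihydro-2H-chromen-3-yl benzoate | O([C@@H]1c2ccc(OCc3ccccc3)c(OCc3ccccc3)c2O[C@H](c2ccc(OCc3ccccc3)cc2)[C@@H]1OC(=O)c1ccccc1)[C@@H]1c2ccc(OCc3ccccc3)c(OCc3ccccc3)c2O[C@@H](c2ccc(OCc3ccccc3)cc2)[C@@H]1O | intermediate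
21 | (2R,3R,4R)-7,8-bis(benzyloxy)-2-[4-(benzyloxy)phenyl]-4-{[(2S,3R,4R)-7,8-bis(benzyloxy)-2-[4-(benzyloxy)phenyl]-3-hydroxy-3,4-dihydro-2H-chromen-4-yl]oxy}-3,4-dihydro-2H-chromen-3-ol | O([C@@H]1c2ccc(OCc3ccccc3)c(OCc3ccccc3)c2O[C@H](c2ccc(OCc3ccccc3)cc2)[C@@H]1O)[C@@H]1c2ccc(OCc3ccccc3)c(OCc3ccccc3)c2O[C@@H](c2ccc(OCc3ccccc3)cc2)[C@@H]1O | intermediate
22 | (2R,3R,4R)-2-(4-hydroxyphenyl)-4-{[(2S,3R,4R)-3,7,8-trihydroxy-2-(4-hydroxyphenyl)-3,4-dihydro-2H-chromen-4-yl]oxy}-3,4-dihydro-2H-chromene-3,7,8-triol | Oc1ccc([C@H]2Oc3c(ccc(O)c3O)[C@@H](O[C@@H]3c4ccc(O)c(O)c4O[C@@H](c4ccc(O)cc4)[C@@H]3O)[C@H]2O)cc1 | target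

**Total step count:** 18.
**Longest linear sequence:** 12 steps (steps 2, 3, 4, 10, 11, 12, 13, 14, 15, 16, 17, 18).

**Steps most likely to fail**

1. Step 8. The α-aryl-α-aryloxy aldehyde may epimerise at C2 before it cyclises, SmI2 may expel the aryloxide instead of coupling, or the relay from C2 may be incomplete. The fallback closes the same bond by metathesis and sets out from 8. Methylenation of the aryl aldehyde (Ph3PCH3Br, KN(SiMe3)2, THF, −78 to 0 °C) should give 1,2-bis(benzyloxy)-3-{[(1R)-1-[4-(benzyloxy)phenyl]prop-2-en-1-yl]oxy}-4-ethenylbenzene F1. Ring-closing metathesis (second-generation Grubbs catalyst, CH2Cl2, 40 °C) should give (2R)-7,8-bis(benzyloxy)-2-[4-(benzyloxy)phenyl]-2H-chromene F2. Dihydroxylation with OsO4 (cat.) and N-methylmorpholine N-oxide in acetone/water should occur anti to the 2-aryl group, and the route is rejoined at 11.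

2. Step 16. The alcohol may enter on the wrong face of the C4 cation and give the 3,4-trans ether, or the donor may condense with itself through its free 3-OH. The fallback replaces the cation donor by an epoxide. It sets out from 8 and runs through diene F1 and chromene F2 as above. Dimethyldioxirane (acetone/CH2Cl2, −40 °C) should epoxidise F2 on the face away from the aryl group to (2S)-7,8-bis(benzyloxy)-2-[4-(benzyloxy)phenyl]-3,4-epoxy-3,4-dihydro-2H-chromene (oxirane trans to the 2-aryl group) F3. This electrophile has no free hydroxyl. Alcohol 19 with ZnCl2 (THF, −78 °C) should open it at the benzylic C4 on the side of the departing oxygen, and the route is rejoined at 20.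

3. Step 14. The activated α-ketol may eliminate or ring-open, or the cis benzoate may epimerise back to trans during the Mitsunobu inversion. The fallback builds the 2,3-cis relation by ketone reduction and sets out from 13. Methylenation (Ph3PCH3Br, KN(SiMe3)2, THF) should give 1,2-bis(benzyloxy)-3-{[(1S)-1-[4-(benzyloxy)phenyl]prop-2-en-1-yl]oxy}-4-ethenylbenzene F4, and ring-closing metathesis (second-generation Grubbs catalyst, CH2Cl2, 40 °C) should give (2S)-7,8-bis(benzyloxy)-2-[4-(benzyloxy)phenyl]-2H-chromene F5. Hydroboration–oxidation (BH3·SMe2, then NaOH/H2O2), with boron adding to C3 anti to the aryl group, should give (2R,3S)-7,8-bis(benzyloxy)-2-[4-(benzyloxy)phenyl]-3,4-dihydro-2H-chromen-3-ol F6. Dess–Martin periodinane should oxidise it to (2R)-7,8-bis(benzyloxy)-2-[4-(benzyloxy)phenyl]-2H-chromen-3(4H)-one F7. LiBH(s-Bu)3 (THF, −78 °C), delivering hydride anti to the aryl group, should give (2R,3R)-7,8-bis(benzyloxy)-2-[4-(benzyloxy)phenyl]-3,4-dihydro-2H-chromen-3-ol F8. Benzoyl chloride/pyridine should give (2R,3R)-7,8-bis(benzyloxy)-2-[4-(benzyloxy)phenyl]-3,4-dihydro-2H-chromen-3-yl benzoate F9. DDQ (2.5 equiv) in wet dioxane should then oxidise C4–H through the 4-ol to the ketone, and the route is rejoined at 18.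

**Further compounds**

F1 | step 8 | 1,2-bis(benzyloxy)-3-{[(1R)-1-[4-(benzyloxy)phenyl]prop-2-en-1-yl]oxy}-4-ethenylbenzene | C=C[C@@H](Oc1c(C=C)ccc(OCc2ccccc2)c1OCc1ccccc1)c1ccc(OCc2ccccc2)cc1
F2 | step 8 | (2R)-7,8-bis(benzyloxy)-2-[4-(benzyloxy)phenyl]-2H-chromene | C1=C[C@H](c2ccc(OCc3ccccc3)cc2)Oc2c1ccc(OCc1ccccc1)c2OCc1ccccc1
F3 | step 16 | (2S)-7,8-bis(benzyloxy)-2-[4-(benzyloxy)phenyl]-3,4-epoxy-3,4-dihydro-2H-chromene (oxirane trans to the 2-aryl group) | O1[C@@H]2c3ccc(OCc4ccccc4)c(OCc4ccccc4)c3O[C@@H](c3ccc(OCc4ccccc4)cc3)[C@@H]21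
F4 | step 14 | 1,2-bis(benzyloxy)-3-{[(1S)-1-[4-(benzyloxy)phenyl]prop-2-en-1-yl]oxy}-4-ethenylbenzene | C=C[C@H](Oc1c(C=C)ccc(OCc2ccccc2)c1OCc1ccccc1)c1ccc(OCc2ccccc2)cc1
F5 | step 14 | (2S)-7,8-bis(benzyloxy)-2-[4-(benzyloxy)phenyl]-2H-chromene | C1=C[C@@H](c2ccc(OCc3ccccc3)cc2)Oc2c1ccc(OCc1ccccc1)c2OCc1ccccc1
F6 | step 14 | (2R,3S)-7,8-bis(benzyloxy)-2-[4-(benzyloxy)phenyl]-3,4-dihydro-2H-chromen-3-ol | C1c2ccc(OCc3ccccc3)c(OCc3ccccc3)c2O[C@H](c2ccc(OCc3ccccc3)cc2)[C@H]1O
F7 | step 14 | (2R)-7,8-bis(benzyloxy)-2-[4-(benzyloxy)phenyl]-2H-chromen-3(4H)-one | O=C1Cc2ccc(OCc3ccccc3)c(OCc3ccccc3)c2O[C@@H]1c1ccc(OCc2ccccc2)cc1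
F8 | step 14 | (2R,3R)-7,8-bis(benzyloxy)-2-[4-(benzyloxy)phenyl]-3,4-dihydro-2H-chromen-3-ol | C1c2ccc(OCc3ccccc3)c(OCc3ccccc3)c2O[C@H](c2ccc(OCc3ccccc3)cc2)[C@@H]1O
F9 | step 14 | (2R,3R)-7,8-bis(benzyloxy)-2-[4-(benzyloxy)phenyl]-3,4-dihydro-2H-chromen-3-yl benzoate | C1c2ccc(OCc3ccccc3)c(OCc3ccccc3)c2O[C@H](c2ccc(OCc3ccccc3)cc2)[C@@H]1OC(=O)c1ccccc1
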